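80.0% of the substrate charged is the ceiling for Sunday's flask: each product takes up one coupling partner overall, and c(coupling partner) starts at 0.120 M, lower than c(substrate) at 0.150 M, so the coupling partner is the limiting reagent.

| setting | Saturday's | Wednesday's | Thursday's | Sunday's |
|---|---|---|---|---|
| substrate | 0.150 M | 0.220 M | 0.150 M | 0.150 M |
| coupling partner | 0.120 M | 0.120 M | 0.360 M | 0.120 M |
| time |  |  |  | 180 min |

| Saturday's run: time / min | Saturday's run: [product] / M | Wednesday's run: time / min | Wednesday's run: [product] / M | Thursday's run: time / min | Thursday's run: [product] / M |
|---|---|---|---|---|---|
| 1.2 | 1 × 10⁻⁴ | 1.2 | 0.0011 | 1.2 | 0.0116 |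
| 2.3 | 0.0016 | 2.3 | 0 | 2.3 | 0.0265 |
| 4.3 | 0.0061 | 4.3 | 0.0050 | 4.3 | 0.0616 |
| 8.3 | 0.0210 | 8.3 | 0.0167 | 8.3 | 0.1265 |
| 16 | 0.0729 | 16 | 0.0812 | 16 | 0.1478 |
| 30 | 0.1170 | 30 | 0.1188 | 30 | 0.1487 |

(scatter of a reading: 8 × 10⁻⁴ M)

* apparent order in [coupling partner] of the starting rate, round the charge of the Saturday's run (the rate where two percent of its substrate have turned into product)
* apparent order in [substrate] of the starting rate, round the charge of the Saturday's run (the rate where two percent of its substrate have turned into product) (one fixed amount of product, the same in the runs compared)
* product in the Sunday's run at 180 min, as a share of the substrate charged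

- Overall: substrate + coupling partner -> product.
- Constant volume, constant temperature.
- What is held in complexes is read along with the free species.
- "The second partner" is coupling partner.
- An order is taken over about fifteen percent of the charge, up and down.

Take a first floor from Saturday's flask, charged like Sunday's: its last reading, at 30 min, is already 78.0% of the substrate charged. Now tighten the bracket. Call the gap the distance of c(product) below 0.120 M. In Saturday's flask the gap falls from 0.0471 M at 16 min to 0.00300 M at 30 min. Replace that stretch by its mean: 0.197 /min is the closing constant, the mean fraction of the gap lost per minute. Sunday's remaining 150 min then hold 29.6 lifetimes of the gap, which puts the mean curve on the ceiling.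

Check the error of that mean. The constant read from these readings is not steady: the stretch before gives 0.0965 /min, less than 0.197 /min. So take a second tail, a gap whose rate of closing goes with its square, through the same two readings: its constant is 22.3 /M/min. In Sunday's flask that leaves an estimated gap of 2.72 × 10⁻⁴ M at 180 min and raises the floor to 79.8%. My bracket is therefore 79.8% to 80.0%.

The forecast gives 79.7%, with orders 1.4 in c(coupling partner) and −0.3 in c(substrate), and says: “All runs go essentially to completion on the limiting reagent”. Its 79.7% stands just outside that bracket, next to my floor of 79.8%.

The flask gives 80.0%, with orders 1.5 and −0.067; the forecast's substrate order parts from this, for at equal product Wednesday's rate is 0.95 of Saturday's.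

substrate + 2 coupling partner → product + coupling partner (9.420 /M²/min); substrate + coupling partner ⇌ idle substrate-reagent adduct, settled at all times (37.90 /M); substrate + coupling partner + product → 2 product (120.6 /M²/min) At 0.197 /min, Sunday's gap would pass the scatter of 8 × 10⁻⁴ M at 36.7 min, earlier than 180 min. Carry 0.197 /min to Wednesday's flask: from its gap at 16 min, the estimate puts product at half its substrate charge at 22.9 min, and the flask gives 21.5 min.

The numbers in the tables were generated by integration for an exercise; scatter was added.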